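**Strategy.** The target is a neo-clerodane (clerodane numbering below). Ring B hides a Giese/aldol retron: C10 is β and the C8 carbinol is β′ to the C11 carbon on quaternary C9, and C5 bears a methyl (C19). Everything rests on cutting C5–C10 and C8–C9 together. An acyclic triad (1,1-disubstituted alkene C5=C19, (E)-enal C10=C9–C11, C8 methyl ketone; 1-acetoxy and tartrate-derived 6,7-diol centres preset) is cyclised by iron-hydride hydrogen-atom transfer. The tertiary C5 radical closes ring A onto C10 and the resulting C9 enolate closes ring B onto C8, creating C5, C10, C9 and C8 in one operation. Side chain, C4 methylene and esters follow.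

Key step: step 10

Remark: positions follow the clerodane skeleton (ring A = C1–C5, C10; ring B = C5–C10; side chain C11–C16; C17 on C8, C18 on C4, C19 on C5, C20 on C9; β = face of H-10). The C4 carbinol made in step 8 is assumed to form as both epimers; it is carried as such (C4 left open in 14–18) and erased by oxidation in step 11.

Step 1
Reactants: 1 acrolein
Product: 3 (3R)-hexa-1,5-dien-3-ol, via borinate 2 (not isolated)
Conditions: (+)-Ipc2B(allyl), Et2O, −78 °C; then NaOH, H2O2
Reagents that add atoms: (+)-B-allyldiisopinocampheylborane, C=CCB([C@H]1C[C@H]2C[C@@H]([C@@H]1C)C2(C)C)[C@H]1C[C@H]2C[C@@H]([C@@H]1C)C2(C)C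
Why: Brown allylboration through a chair Zimmerman–Traxler transition state, in which the (+)-isopinocampheyl groups direct allyl transfer to one aldehyde face and give the (R)-carbinol (C1 of the target).

Step 2
Reactants: 3 (3R)-hexa-1,5-dien-3-ol
Product: 4 (3R)-hexa-1,5-dien-3-yl acetate
Conditions: Ac2O, pyridine, DMAP (cat.), CH2Cl2, 0 °C to rt
Reagents that add atoms: acetic anhydride, CC(=O)OC(C)=O
Why: DMAP-catalysed acetylation installs the C1 acetate of the target at the outset without touching the stereocentre.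

Step 3
Reactants: 4 (3R)-hexa-1,5-dien-3-yl acetate
Product: 6 (3R)-6-hydroxyhex-1-en-3-yl acetate, via alkylborane 5 (not isolated)
Conditions: 9-BBN, THF, 0 °C to rt; then H2O2, aq NaOAc
Reagents that add atoms: hydrogen peroxide, OO
Why: Chemoselective anti-Markovnikov hydroboration, since 9-BBN attacks the unhindered allyl-type alkene much faster than the vinyl group deactivated by the neighbouring acetoxy-bearing carbon, and buffered oxidation keeps the acetate.

Step 4
Reactants: 6 (3R)-6-hydroxyhex-1-en-3-yl acetate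
Product: 7 (3R)-6-oxohex-1-en-3-yl acetate
Conditions: Dess–Martin periodinane, NaHCO3, CH2Cl2, rt
Reagents that add atoms: none
Why: Dess–Martin oxidation of the primary alcohol to the aldehyde under buffered conditions that leave the allylic acetate and its stereocentre intact.

Step 5
Reactants: 8 dimethyl (4S,5S)-2,2-dimethyl-1,3-dioxolane-4,5-dicarboxylate
Product: 9 bis-Weinreb amide
Conditions: MeNH(OMe)·HCl, i-PrMgCl, THF, −20 to 0 °C
Reagents that add atoms: N,O-dimethylhydroxylamine hydrochloride, CNOC.Cl
Why: Magnesium-amide aminolysis of both esters (Weinreb amide formation) proceeds without epimerising the acetal-bearing centres, whose trans arrangement is also the thermodynamic one.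

Step 6
Reactants: 9 bis-Weinreb amide
Product: 10 C2-symmetric diketone
Conditions: MeMgBr, THF, −78 to 0 °C
Reagents that add atoms: methylmagnesium bromide, C[Mg]Br
Why: Grignard addition to a Weinreb amide stops at the ketone because the magnesium chelate only collapses on work-up.

Step 7
Reactants: 10 C2-symmetric diketone
Product: 12 mono enol triflate, via potassium enolate 11 (not isolated)
Conditions: KN(SiMe3)2 (1.0 equiv), PhNTf2, THF, −78 °C
Reagents that add atoms: N-phenylbis(trifluoromethanesulfonimide), O=S(=O)(N(c1ccccc1)S(=O)(=O)C(F)(F)F)C(F)(F)F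
Why: Kinetic deprotonation of one methyl group and O-triflation of the enolate give the alkenyl triflate, and because the two acetyl groups are equivalent by C2 symmetry only one mono-triflate can form.

Step 8
Reactants: 7 (3R)-6-oxohex-1-en-3-yl acetate; 12 mono enol triflate
Product: 14 allylic alcohol, via alkenylchromium 13 (not isolated)
Conditions: CrCl2, NiCl2 (cat.), DMF, rt
Reagents that add atoms: none
Why: Nozaki–Hiyama–Kishi coupling, in which zerovalent nickel inserts into the alkenyl triflate and the derived trivalent alkenylchromium adds only to the aldehyde (methyl ketone and acetate survive); the new C4 carbinol centre is expected as both epimers, which is harmless.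

Step 9
Reactants: 14 allylic alcohol
Product: 15 ene–enal–ketone
Conditions: methacrolein (excess), second-generation Hoveyda–Grubbs catalyst, CH2Cl2, 40 °C
Reagents that add atoms: methacrolein, CC(=C)C=O
Why: Olefin cross-metathesis engages only the monosubstituted vinyl group (the 1,1-disubstituted alkene flanked by two oxygenated carbons cannot load the carbene) and gives the thermodynamically favoured (E)-2-methyl enal.

Step 10
Reactants: 15 ene–enal–ketone
Product: 18 trans-decalin hydroxy aldehyde, via C5 radical 16 (not isolated), via iron enolate 17 (not isolated)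
Conditions: Fe(acac)3, PhSiH3, EtOH/(CH2OH)2, rt
Reagents that add atoms: none
Why: The iron hydride formed from Fe(acac)3 and PhSiH3 transfers a hydrogen atom to the terminal carbon of the C5=C19 alkene, creating the C19 methyl and the nucleophilic tertiary C5 radical 16; this adds to C10 of the enal, the α-formyl radical is reduced by divalent iron to the C9 enolate 17, and 17 adds to the C8 methyl ketone. The closest known reaction type is the iron-hydride-initiated radical–polar crossover Giese/aldol annulation of alkene–enal–ketone triads used to build decalinols. Ring A closes by 6-exo-trig radical cyclisation through a chair in which the C1 acetoxy group is equatorial (its C–H eclipses the enal plane to avoid A(1,3) strain with the C9 methyl), which fixes C10, and in which the bulky dioxolanyl branch on C5 is equatorial, which fixes C5 (methyl axial) and the trans ring fusion. Ring B closes by 6-(enolexo)-exo-trig aldol through a chair fused to the trans-dioxolane (both ring oxygens equatorial), with the C9 methyl axial and the formyl group equatorial, and with the C8 methyl equatorial and the alkoxide axial and bridged by iron to the enolate oxygen, which sets C9 and C8. The step needs hydrogen-atom transfer to the electron-rich 1,1-disubstituted alkene and not to the enal, and cyclisation faster than reduction of the radical; the alkene substitution pattern and the activated acceptor held five atoms away secure both. All three preset oxygen substituents (O1, O6, O7) are equatorial in the chair–chair product, so the tartrate and C1 centres reinforce each other.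

Step 11
Reactants: 18 trans-decalin hydroxy aldehyde
Product: 19 4-keto aldehyde
Conditions: Dess–Martin periodinane, pyridine, CH2Cl2, rt
Reagents that add atoms: none
Why: Dess–Martin oxidation of the only secondary alcohol converts both C4 epimers into one ketone, while the aldehyde and the tertiary alcohol are inert.

Step 12
Reactants: 19 4-keto aldehyde; 20 1-(tert-butyldimethylsilyloxy)propan-2-one
Product: 22 (11S)-aldol, via lithium enolate 21 (not isolated)
Conditions: 20, LiN(i-Pr)2, THF, −78 °C; then 19, −78 °C; aq NH4Cl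
Reagents that add atoms: none
Why: Aldol addition of the kinetic methyl-side lithium enolate to the aldehyde (the hindered C4 ketone is untouched), in which lithium bridges the C8 oxygen and the formyl oxygen and the enolate enters from the face flanked by the axial C9 methyl rather than by C10, which should give 11S (chelation-controlled 1,3-induction).

Step 13
Reactants: 22 (11S)-aldol
Product: 23 11-acetate
Conditions: Ac2O, DMAP, pyridine, CH2Cl2, rt
Reagents that add atoms: acetic anhydride, CC(=O)OC(C)=O
Why: DMAP-catalysed acetylation of the secondary C11 alcohol, the axial tertiary C8 hydroxyl being too hindered to react.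

Step 14
Reactants: 23 11-acetate
Product: 24 primary ketol
Conditions: HF·pyridine, pyridine, THF, 0 °C to rt
Reagents that add atoms: none
Why: Fluoride cleavage of the primary silyl ether under buffered, non-basic conditions that spare the β-acetoxy ketone, the acetates and the acetonide.

Step 15
Reactants: 24 primary ketol
Product: 26 butenolide ketone, via ylide ester 25 (not isolated)
Conditions: Ph3P=C=C=O, toluene, 80 °C
Reagents that add atoms: (triphenylphosphoranylidene)ketene, O=C=C=P(c1ccccc1)(c1ccccc1)c1ccccc1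
Why: Bestmann ylide lactonisation, in which the primary hydroxyl adds to the cumulated ylide and the resulting phosphoranylidene acetate undergoes intramolecular Wittig reaction with the C13 ketone to close the butenolide.

Step 16
Reactants: 26 butenolide ketone
Product: 27 4(18)-methylene acetonide
Conditions: Zn, CH2Br2, TiCl4, THF/CH2Cl2, 0 °C to rt
Reagents that add atoms: dibromomethane, BrCBr
Why: Takai–Lombardo methylenation, whose weakly basic zinc–titanium methylene reagent converts the hindered C4 ketone (the only ketone left) into the exocyclic alkene without touching esters, butenolide or the tertiary alcohol.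

Step 17
Reactants: 27 4(18)-methylene acetonide
Product: 28 6α,7β,8β-triol
Conditions: AcOH/H2O (4:1), 40 °C
Reagents that add atoms: none
Why: Acidic hydrolysis of the strained trans-fused isopropylidene acetal frees the diol, while acetates, butenolide and the exocyclic alkene tolerate aqueous acetic acid.

Step 18
Reactants: 28 6α,7β,8β-triol
Product: 29 7-isobutyrate
Conditions: i-PrCOCl (1.1 equiv), 2,4,6-collidine, CH2Cl2, −40 to 0 °C
Reagents that add atoms: isobutyryl chloride, CC(C)C(Cl)=O
Why: Regioselective acylation, because the equatorial 7β-hydroxyl is the most accessible one (6α-OH is wedged between quaternary C5 and the peri C4 methylene, 8β-OH is tertiary and axial).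

Step 19
Reactants: 29 7-isobutyrate
Product: 30 CNP0266716.1
Conditions: Ac2O, DMAP, Et3N, CH2Cl2, rt
Reagents that add atoms: acetic anhydride, CC(=O)OC(C)=O
Why: DMAP-catalysed acetylation of the remaining secondary 6α-hydroxyl, the tertiary 8β-hydroxyl staying free.

**Compound list**

1 | acrolein (prop-2-enal) | C=CC=O | starting material
2 | (3R)-hexa-1,5-dien-3-yl bis[(+)-isopinocampheyl]borinate | C=CC[C@H](C=C)OB([C@H]1C[C@H]2C[C@@H]([C@@H]1C)C2(C)C)[C@H]1C[C@H]2C[C@@H]([C@@H]1C)C2(C)C | intermediate
3 | (3R)-hexa-1,5-dien-3-ol | C=C[C@H](O)CC=C | intermediate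
4 | (3R)-hexa-1,5-dien-3-yl acetate | C=C[C@H](OC(C)=O)CC=C | intermediate
5 | B-[(4R)-4-acetoxyhex-5-enyl]-9-borabicyclo[3.3.1]nonane | C=C[C@H](OC(C)=O)CCCB1C2CCCC1CCC2 | intermediate
6 | (3R)-6-hydroxyhex-1-en-3-yl acetate | C=C[C@H](OC(C)=O)CCCO | intermediate
7 | (3R)-6-oxohex-1-en-3-yl acetate [(4R)-4-acetoxyhex-5-enal] | C=C[C@H](OC(C)=O)CCC=O | intermediate
8 | dimethyl (4S,5S)-2,2-dimethyl-1,3-dioxolane-4,5-dicarboxylate (D-tartrate acetonide) | COC(=O)[C@H]1OC(C)(C)O[C@@H]1C(=O)OC | starting material
9 | (4S,5S)-N4,N5-dimethoxy-N4,N5,2,2-tetramethyl-1,3-dioxolane-4,5-dicarboxamide | CON(C)C(=O)[C@H]1OC(C)(C)O[C@@H]1C(=O)N(C)OC | intermediate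
10 | 1,1'-[(4S,5S)-2,2-dimethyl-1,3-dioxolane-4,5-diyl]di(ethan-1-one) | CC(=O)[C@H]1OC(C)(C)O[C@@H]1C(C)=O | intermediate
11 | mono potassium enolate of 10 | [K+].C=C([O-])[C@H]1OC(C)(C)O[C@@H]1C(C)=O | intermediate
12 | 1-[(4S,5S)-5-acetyl-2,2-dimethyl-1,3-dioxolan-4-yl]ethenyl trifluoromethanesulfonate | C=C(OS(=O)(=O)C(F)(F)F)[C@H]1OC(C)(C)O[C@@H]1C(C)=O | intermediate
13 | trivalent alkenylchromium dichloride derived from 12 | C=C([Cr](Cl)Cl)[C@H]1OC(C)(C)O[C@@H]1C(C)=O | intermediate
14 | (3R)-7-[(4R,5S)-5-acetyl-2,2-dimethyl-1,3-dioxolan-4-yl]-6-hydroxyocta-1,7-dien-3-yl acetate (both C6 epimers = clerodane C4) | C=C[C@H](OC(C)=O)CCC(O)C(=C)[C@H]1OC(C)(C)O[C@@H]1C(C)=O | intermediate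
15 | (2E,4R)-4-acetoxy-8-[(4R,5S)-5-acetyl-2,2-dimethyl-1,3-dioxolan-4-yl]-7-hydroxy-2-methylnona-2,8-dienal (both C7 epimers = clerodane C4) | O=C/C(C)=C/[C@H](OC(C)=O)CCC(O)C(=C)[C@H]1OC(C)(C)O[C@@H]1C(C)=O | intermediate
16 | tertiary C5 radical formed from 15 by hydrogen-atom transfer to C19 | O=C/C(C)=C/[C@H](OC(C)=O)CCC(O)[C](C)[C@H]1OC(C)(C)O[C@@H]1C(C)=O | intermediate
17 | ring A cyclised C9 enolate (iron-bound, drawn as the enolate anion; 1β-OAc, 5α-Me, 10β-H) | OC1CC[C@@H](OC(C)=O)[C@H](C(C)=C[O-])[C@@]1(C)[C@H]2OC(C)(C)O[C@@H]2C(C)=O | intermediate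
18 | trans-decalin hydroxy aldehyde: 1β-OAc, 4-OH (both epimers), 5α-Me, 6α,7β-O-isopropylidene, 8β-OH, 8α-Me, 9α-Me, 9β-CHO, 10β-H | OC1CC[C@@H](OC(C)=O)[C@H]2[C@@]1(C)[C@H]3OC(C)(C)O[C@@H]3[C@](C)(O)[C@]2(C)C=O | intermediate
19 | 4-keto analogue of 18 (4-oxo, otherwise as 18) | O=C1CC[C@@H](OC(C)=O)[C@H]2[C@@]1(C)[C@H]3OC(C)(C)O[C@@H]3[C@](C)(O)[C@]2(C)C=O | intermediate
20 | 1-(tert-butyldimethylsilyloxy)propan-2-one | CC(=O)CO[Si](C)(C)C(C)(C)C | starting material
21 | lithium enolate of 20 (methyl side) | [Li+].C=C([O-])CO[Si](C)(C)C(C)(C)C | intermediate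
22 | (11S)-aldol: 19 with 9β-CH(OH)CH2C(=O)CH2OTBS in place of 9β-CHO | O=C1CC[C@@H](OC(C)=O)[C@H]2[C@@]1(C)[C@H]3OC(C)(C)O[C@@H]3[C@](C)(O)[C@]2(C)[C@H](CC(=O)CO[Si](C)(C)C(C)(C)C)O | intermediate
23 | 11-O-acetate of 22 | O=C1CC[C@@H](OC(C)=O)[C@H]2[C@@]1(C)[C@H]3OC(C)(C)O[C@@H]3[C@](C)(O)[C@]2(C)[C@H](CC(=O)CO[Si](C)(C)C(C)(C)C)OC(C)=O | intermediate
24 | 16-hydroxy-13-ketone (desilylated 23) | O=C1CC[C@@H](OC(C)=O)[C@H]2[C@@]1(C)[C@H]3OC(C)(C)O[C@@H]3[C@](C)(O)[C@]2(C)[C@H](CC(=O)CO)OC(C)=O | intermediate
25 | 16-O-(triphenylphosphoranylidene)acetate of 24 | O=C1CC[C@@H](OC(C)=O)[C@H]2[C@@]1(C)[C@H]3OC(C)(C)O[C@@H]3[C@](C)(O)[C@]2(C)[C@H](CC(=O)COC(=O)C=P(c1ccccc1)(c1ccccc1)c1ccccc1)OC(C)=O | intermediate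
26 | 4-oxo-15,16-olide: 1β,11S-diacetoxy, 6α,7β-O-isopropylidene, 8β-OH, butenolide installed | O=C1CC[C@@H](OC(C)=O)[C@H]2[C@@]1(C)[C@H]3OC(C)(C)O[C@@H]3[C@](C)(O)[C@]2(C)[C@H](CC1=CC(=O)OC1)OC(C)=O | intermediate
27 | 4(18)-methylene analogue of 26 | C=C1CC[C@@H](OC(C)=O)[C@H]2[C@@]1(C)[C@H]3OC(C)(C)O[C@@H]3[C@](C)(O)[C@]2(C)[C@H](CC1=CC(=O)OC1)OC(C)=O | intermediate
28 | 6α,7β,8β-triol (1β,11S-diacetate) | C=C1CC[C@@H](OC(C)=O)[C@H]2[C@@]1(C)[C@@H](O)[C@H](O)[C@](C)(O)[C@]2(C)[C@H](CC1=CC(=O)OC1)OC(C)=O | intermediate
29 | 7β-isobutyrate of 28 (6α-OH and 8β-OH free) | C=C1CC[C@@H](OC(C)=O)[C@H]2[C@@]1(C)[C@@H](O)[C@H](OC(=O)C(C)C)[C@](C)(O)[C@]2(C)[C@H](CC1=CC(=O)OC1)OC(C)=O | intermediate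
30 | CNP0266716.1 (1β,6α,11S-triacetoxy-7β-isobutyryloxy-8β-hydroxy-neo-cleroda-4(18),13-dien-15,16-olide) | C=C1CC[C@@H](OC(C)=O)[C@H]2[C@@]1(C)[C@@H](OC(C)=O)[C@H](OC(=O)C(C)C)[C@](C)(O)[C@]2(C)[C@H](CC1=CC(=O)OC1)OC(C)=O | target

**Total step count:** 19
**Longest linear sequence:** 16 steps (steps 1–4 and 8–19; steps 5–7 build the second fragment)

**Steps most likely to fail**

Step 10. The C9 enolate may be protonated by the alcohol solvent before it reaches the C8 ketone, or ring B may close with poor facial control because of the strain of the trans-fused dioxolane. The fallback sets out from 15 and separates the two bond formations. The same iron-hydride radical cyclisation is run so that the enolate is simply protonated, giving the ring A keto aldehyde F1 (C9 epimers). Ring B is then closed in a separate, thermodynamically controlled intramolecular aldol reaction (piperidinium acetate, benzene, 40 °C), in which the all-equatorial chair product should be the sink. The route is rejoined at 18.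

Step 12. Facial selectivity in the enolate addition to the neopentyl aldehyde may be poor if lithium chelation between O8 and the formyl oxygen does not dominate over open-chain (Felkin-type) attack. The fallback sets out from 19 and uses reagent control. Allylboration with the (−)-diisopinocampheyl 2-(tert-butyldimethylsilyloxymethyl)allylborane gives the (11S)-homoallylic alcohol F2. Acetylation (Ac2O, DMAP) gives the 11-acetate F3, and ozonolysis (O3, then Me2S; no other alkene is present at this stage) unveils the C13 ketone. The route is rejoined at 23.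

Step 18. Acylation may spread over O6 and O7, or the isobutyryl group may migrate between them. The fallback sets out from 28 and differentiates the hydroxyls by ring geometry. Thermodynamic acetalisation (2,2-dimethoxypropane, PPTS) protects the cis-7β,8β-diol as the 7,8-O-isopropylidene 6α-alcohol F4. Acetylation of the only free hydroxyl gives the 6-acetate F5. Aqueous acetic acid then releases the 6-O-acetyl-7β,8β-diol F6, whose single secondary hydroxyl is acylated with isobutyryl chloride (pyridine, DMAP). The route is rejoined at 30.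

**Further compounds**

F1 | step 10 | ring A keto aldehyde (monocyclic Giese product; C4 and C9 epimers) | OC1CC[C@@H](OC(C)=O)[C@H](C(C)C=O)[C@@]1(C)[C@H]2OC(C)(C)O[C@@H]2C(C)=O
F2 | step 12 | (11S)-homoallylic alcohol: 19 with 9β-CH(OH)CH2C(=CH2)CH2OTBS | O=C1CC[C@@H](OC(C)=O)[C@H]2[C@@]1(C)[C@H]3OC(C)(C)O[C@@H]3[C@](C)(O)[C@]2(C)[C@H](CC(=C)CO[Si](C)(C)C(C)(C)C)O
F3 | step 12 | 11-O-acetate of F2 | O=C1CC[C@@H](OC(C)=O)[C@H]2[C@@]1(C)[C@H]3OC(C)(C)O[C@@H]3[C@](C)(O)[C@]2(C)[C@H](CC(=C)CO[Si](C)(C)C(C)(C)C)OC(C)=O
F4 | step 18 | 7β,8β-O-isopropylidene 6α-alcohol | C=C1CC[C@@H](OC(C)=O)[C@H]2[C@@]1(C)[C@@H](O)[C@@H]3OC(C)(C)O[C@]3(C)[C@]2(C)[C@H](CC1=CC(=O)OC1)OC(C)=O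
F5 | step 18 | 6-O-acetate of F4 | C=C1CC[C@@H](OC(C)=O)[C@H]2[C@@]1(C)[C@@H](OC(C)=O)[C@@H]3OC(C)(C)O[C@]3(C)[C@]2(C)[C@H](CC1=CC(=O)OC1)OC(C)=O
F6 | step 18 | 6-O-acetyl-7β,8β-diol | C=C1CC[C@@H](OC(C)=O)[C@H]2[C@@]1(C)[C@@H](OC(C)=O)[C@H](O)[C@](C)(O)[C@]2(C)[C@H](CC1=CC(=O)OC1)OC(C)=O
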